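The easy step was to divide isomer of the product by target in each run and to take equal amounts, a quotient of 1, as the zero of my scale. My decision was whether a sample of the new flask at 12 h was worth taking as nearly clean target, and whether its reagent charge should be changed for that purpose.

common to all: substrate 20 mM

|  | reagent | remark | time |
|---|---|---|---|
| red | 40 mM | run made earlier |  |
| green | 160 mM | run made earlier |  |
| flask | 80.0 mM |  | 15 d |

| run | time / d | isomer of the product / % | target / % | substrate / % |
|---|---|---|---|---|
| red | 0.625 | 0 | 2 | 96 |
| red | 1.25 | 0 | 2 | 84 |
| red | 2.50 | 4 | 11 | 80 |
| red | 5.00 | 7 | 11 | 63 |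
| red | 10.0 | 6 | 8 | 43 |
| green | 1.67 | 5 | 20 | 55 |
| green | 4.00 | 16 | 19 | 19 |
| green | 5.00 | 16 | 16 | 17 |
| green | 8.00 | 11 | 10 | 5 |
| green | 10.0 | 12 | 5 | 3 |

(standard deviation of a reading: 2 percentage points)

* ratio of isomer of the product to target at 12 h
* ratio of isomer of the product to target at 15 d
* which of isomer of the product and target there is more of at 15 d

- the analysis behind the earlier runs scatters by 2 percentage points, standard deviation

The earliest readings with target well above the scatter gave 0.364 in the red run at 2.50 d and 0.250 in the green run at 1.67 d, although the green run had 4.00 times the reagent. Their difference is smaller than the 0.182 that one scatter in the red isomer reading makes. So I pooled them into ρ = 0.290, the early ratio, summed isomer over summed target, a selectivity factor. The red zero at 1.25 d is no proof of a lag, because ρ on that target reading expects 0.58 percentage points of isomer, less than the scatter. I therefore committed to ρ at 12 h, kept the charge and skipped the sample.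

The forecast gave 0.08 at 12 h, lower than my ρ, and 2.1 at 15 d with isomer of the product ahead, on this ground: “That suggests it forms from target”.

The flask gave 0.403 at 12 h and 1.58 at 15 d, with isomer of the product ahead, 7.28% against 4.61% of target.

    substrate + reagent → intermediate + by-product (k = 0.110 L mol⁻¹ h⁻¹)
    intermediate ⇌ target (K = 12.0, k = 0.0980 h⁻¹)
    intermediate ⇌ isomer of the product (K = 3.60, k = 0.0360 h⁻¹)
    target → over-reaction product (k = 0.0230 h⁻¹)

In the flask the quotient at 12 h stood 1.39 times my ρ and still below the level of 1. The neighbour charged with 20 mM of reagent, a quarter of the flask's charge, takes the same reckoning: the early quotients of the red and green runs had differed by less than the scatter, so I carried ρ over unchanged, although this charge lies below that of either run. That neighbour gave 0.402 at 12 h, level with the flask. At 15 d it held 4.52% of isomer against 3.65% of target, a ratio of 1.24.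

The earlier runs and the new flask were computed on assumed constants; noise was put on by code.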